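3 questions stand on this flask:

- part of the left-handed substrate and right-handed substrate charged together that has reacted at 50 h
- excess of left-handed product over right-handed product in the product at 50 h
- excess of right-handed substrate over left-handed substrate among what is left of the two at 50 h

common to all: left-handed substrate 0.20 M; right-handed substrate 0.20 M
- Wednesday's: reagent 0.16 M; free catalyst 42 mM; run made earlier
- Friday's: reagent 0.16 M; free catalyst 66 mM; run made earlier
- flask: reagent 0.160 M; free catalyst 30 mM; time 50 h

| run | time / h | left-handed substrate / % | right-handed substrate / % | left-handed product / % |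
|---|---|---|---|---|
| Wednesday's | 2.50 | 48 | 47 | 5 |
| Wednesday's | 8.00 | 43 | 48 | 8 |
| Wednesday's | 15.0 | 35 | 46 | 14 |
| Wednesday's | 20.0 | 35 | 45 | 14 |
| Wednesday's | 30.0 | 32 | 48 | 15 |
| Wednesday's | 40.0 | 27 | 44 | 18 |
| Friday's | 3.00 | 41 | 51 | 8 |
| Friday's | 5.00 | 37 | 47 | 11 |
| Friday's | 8.00 | 35 | 44 | 13 |
| Friday's | 15.0 | 32 | 46 | 16 |
| Friday's | 25.0 | 26 | 43 | 18 |
| Friday's | 40.0 | 27 | 44 | 18 |

(standard deviation of a reading: 1.5 percentage points)

- free catalyst is single-handed; left-handed substrate and right-handed substrate are mirror images of each other, charged as a racemate, each of them at the stated concentration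
- the analysis behind the earlier runs scatters by 1.5 percentage points, standard deviation
- an excess is the difference of the two amounts in percent of their sum
- an excess is below zero if the other one leads

The nearest simulated run is Wednesday's, with the same substrates and reagent but [free catalyst] at 42 mM. Charge times clock, the flask at 50 h reaches 0.893 of Wednesday's at 40.0 h. So the flask should react a little less than Wednesday's 29.0 %, with right-handed product taken as the remainder of the balance.

But the flask runs 10.0 h longer, and the product excess seems to follow the clock. At 40.0 h, Friday's run, with more catalyst, reads the same 18 % of left-handed product as Wednesday's, and Wednesday's reading is an excess of 24.1 %.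

In Wednesday's run, right-handed product rises from 5.00 % at 15.0 h to 11.0 % at 40.0 h, while left-handed product leads by about 8 percentage points. Read that gain as racemisation, proportional to the lead. Each point that crosses counts twice against the lead, so this gives the excess half-life, the clock time in which the lead halves if no new product comes: 11.6 h. It is a rough reading, given the scatter of 1.5 points.

Wednesday's excess carried over the extra hours gives about 13.2 % for the flask. The forecast differs: 22 % (12 % to 32 %), “perhaps slightly lower”, with c at 28.5 % and eS at 23 %.

The flask gives c 25.8 %, eP 10.5 % and eS 20.1 %; eP stands 12 points below the forecast.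

    free catalyst ⇌ dormant form (K = 0.450, k = 3.40 × 10⁻⁵ s⁻¹)
    reagent + free catalyst + right-handed substrate → free catalyst + right-handed product (k = 4.20 × 10⁻⁴ M⁻² s⁻¹)
    reagent + free catalyst + left-handed substrate → free catalyst + left-handed product (k = 0.00190 M⁻² s⁻¹)
    free catalyst → spent catalyst (k = 4.60 × 10⁻⁶ s⁻¹)
    left-handed product ⇌ right-handed product (k = 8.30 × 10⁻⁶ s⁻¹)

In the flask at 50 h, left-handed product is still made 1.64 times faster than it is used up, each step taken net. Reckoned with the excess half-life and no new product, the flask's 25.3 % at 25.0 h comes to 5.65 % at 50 h, and the flask stands higher.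

The neighbour with 0.096 M of reagent, otherwise like this flask, has the same clock: 50 h is 4.31 excess half-lives, so its excess is expected near 10.5 %. Computed, it gives 11.4 %, at c 16.3 %.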